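**Retrosynthetic overview**
- The target is cut back first by removing the two C8 methyl groups (dearomatisation is done last), then by shortening the C2 side chain to a vinyl group (hydroboration and B-alkyl Suzuki coupling).
- The strategy rests on the C3=C4 cis double bond of pyran ring B, which joins C4a to the quaternary ether carbon C2, and on the fact that the 4-methylpent-3-enyl chain at C2 can be grown from a vinyl group. C2 can therefore carry two vinyl groups and stay prochiral until an asymmetric ring-closing metathesis forms C3=C4, closes ring B and makes C2 a stereocentre.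
- The triene comes from the (R)-2-methylbutanoyl phloroglucinol by etherification of the hydroxyl para to the acyl group with an enynyl carbonate, ortho-formylation, silylation, methylenation and alkyne semihydrogenation.
- Ring order: ring A is bought as phloroglucinol, ring B is closed in the key step, and ring A is dearomatised in the final step.

Key step: step 9

Assumption: the sense of induction of the chiral molybdenum catalyst cannot be derived with certainty; one enantiomer of the biphenolate is assumed to give (R)-C2, and a check on the first run settles the choice.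

Step 1
Reactants: 1 (R)-2-methylbutanoic acid
Product: 2 (R)-2-methylbutanoyl chloride
Conditions: (COCl)2, DMF (cat.), CH2Cl2, 0 °C to rt; distilled
Reagents that add atoms: oxalyl chloride, O=C(Cl)C(=O)Cl
Why: Acid chloride formation through the chloroiminium (Vilsmeier-type) activator runs without base at or below room temperature, so the α-stereocentre, which is not a reacting atom, should keep its (R) configuration.

Step 2
Reactants: 2 (R)-2-methylbutanoyl chloride; 3 phloroglucinol
Product: 4 (R)-2-methyl-1-(2,4,6-trihydroxyphenyl)butan-1-one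
Conditions: AlCl3 (3.5 equiv), PhNO2/CH2Cl2, 0 °C to rt; 1 M HCl work-up
Reagents that add atoms: none
Why: Friedel–Crafts acylation of the threefold activated, symmetric arene should stop after one acylation because the chelated aryl ketone deactivates the ring, and the non-basic medium at or below room temperature should spare the α-stereocentre.

Step 3
Reactants: 5 3-methylpent-1-en-4-yn-3-ol (racemic)
Product: 6 methyl (3-methylpent-1-en-4-yn-3-yl) carbonate (racemic)
Conditions: n-BuLi (1.05 equiv), THF, −78 °C; ClCO2Me, −78 to 0 °C
Reagents that add atoms: methyl chloroformate, COC(=O)Cl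
Why: O-acylation of the lithium alkoxide (the hydroxyl is deprotonated well before the alkyne C–H) should give the tertiary propargylic carbonate needed as the leaving group of step 4, and its configuration is irrelevant because the carbinol carbon later becomes prochiral.

Step 4
Reactants: 4 (R)-2-methyl-1-(2,4,6-trihydroxyphenyl)butan-1-one; 6 methyl (3-methylpent-1-en-4-yn-3-yl) carbonate
Product: 7 (2R)-1-[2,6-dihydroxy-4-[(3-methylpent-1-en-4-yn-3-yl)oxy]phenyl]-2-methylbutan-1-one (both configurations at the ether carbon)
Conditions: CuCl2·2H2O (2 mol%), DBU (1.2 equiv), MeCN, −5 to 0 °C; 4 in slight excess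
Reagents that add atoms: none
Why: Copper-catalysed propargylic etherification of a phenol with a tertiary propargylic carbonate (copper acetylide, loss of carbonate, phenoxide attack at the propargylic carbon) should take place at the hydroxyl para to the acyl group, because this is the only hydroxyl not hydrogen-bonded to the ketone and the one ionised first by one equivalent of base.

Step 5
Reactants: 7 (2R)-1-[2,6-dihydroxy-4-[(3-methylpent-1-en-4-yn-3-yl)oxy]phenyl]-2-methylbutan-1-one
Product: 8 2,4-dihydroxy-3-[(R)-2-methylbutanoyl]-6-[(3-methylpent-1-en-4-yn-3-yl)oxy]benzaldehyde (both configurations at the ether carbon)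
Conditions: MgCl2 (anhydrous), Et3N, (CH2O)n, THF, 60–65 °C
Reagents that add atoms: paraformaldehyde (source of formaldehyde), C=O
Why: Magnesium-mediated ortho-formylation of a phenol (Casnati–Skattebøl reaction, with a second formaldehyde as hydride acceptor) can reach only the two equivalent free ring carbons, each ortho to a hydroxyl and to the ether oxygen, and it is done while the ether is still the propargylic one, which lies well below its Claisen threshold at this temperature.

Step 6
Reactants: 8 2,4-dihydroxy-3-[(R)-2-methylbutanoyl]-6-[(3-methylpent-1-en-4-yn-3-yl)oxy]benzaldehyde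
Product: 9 2,4-bis(tert-butyldimethylsilyloxy)-3-[(R)-2-methylbutanoyl]-6-[(3-methylpent-1-en-4-yn-3-yl)oxy]benzaldehyde (both configurations at the ether carbon)
Conditions: TBSOTf (2.6 equiv), 2,6-lutidine (4 equiv), CH2Cl2, −78 to 0 °C; used promptly
Reagents that add atoms: tert-butyldimethylsilyl triflate, CC(C)(C)[Si](C)(C)OS(=O)(=O)C(F)(F)F
Why: Silylation with the silyl triflate is fast enough for both chelated, flanked phenols at low temperature, removes the acidic protons that would quench the ylide of step 7 and the molybdenum catalyst of step 9, and with a hindered base at −78 °C should not ionise the tertiary ether.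

Step 7
Reactants: 9 2,4-bis(tert-butyldimethylsilyloxy)-3-[(R)-2-methylbutanoyl]-6-[(3-methylpent-1-en-4-yn-3-yl)oxy]benzaldehyde
Product: 10 (2R)-1-[2,6-bis(tert-butyldimethylsilyloxy)-4-[(3-methylpent-1-en-4-yn-3-yl)oxy]-3-vinylphenyl]-2-methylbutan-1-one (both configurations at the ether carbon)
Conditions: Ph3PCH3Br (1.4 equiv), KOtBu (1.3 equiv), THF, 0 °C; then 9, −78 to 0 °C
Reagents that add atoms: methyltriphenylphosphonium bromide, C[P+](c1ccccc1)(c1ccccc1)c1ccccc1.[Br-]
Why: Wittig methylenation under lithium-free conditions should convert the aldehyde into the vinyl group, while the ketone, flanked by two silyloxy groups and α-branched, is too hindered to be olefinated or enolised at this temperature.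

Step 8
Reactants: 10 (2R)-1-[2,6-bis(tert-butyldimethylsilyloxy)-4-[(3-methylpent-1-en-4-yn-3-yl)oxy]-3-vinylphenyl]-2-methylbutan-1-one
Product: 11 (R)-1-[2,6-bis(tert-butyldimethylsilyloxy)-4-[(3-methylpenta-1,4-dien-3-yl)oxy]-3-vinylphenyl]-2-methylbutan-1-one
Conditions: H2 (1 atm), Pd/CaCO3 poisoned with Pb(OAc)2, quinoline, EtOAc, rt; stopped after 1 equiv H2; purified, dried and used at once
Reagents that add atoms: none
Why: Lindlar semihydrogenation should reduce only the terminal alkyne, which binds to the poisoned palladium surface far more strongly than the monosubstituted alkenes, and it turns the ether carbon into a prochiral centre with two identical vinyl groups, so the unselective configuration from step 4 disappears and the rearrangement-prone bis-allylic aryl ether exists only directly before the key step.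

Step 9
Reactants: 11 (R)-1-[2,6-bis(tert-butyldimethylsilyloxy)-4-[(3-methylpenta-1,4-dien-3-yl)oxy]-3-vinylphenyl]-2-methylbutan-1-one
Product: 12 (R)-1-[(R)-5,7-bis(tert-butyldimethylsilyloxy)-2-methyl-2-vinyl-2H-chromen-6-yl]-2-methylbutan-1-one
Conditions: Mo(N-2,6-iPr2C6H3)(CHCMe2Ph)[3,3'-di-tert-butyl-5,5',6,6'-tetramethylbiphenyl-2,2'-diolate] (5–10 mol%; enantiopure, whichever series gives (R)-C2), C6H6 (0.02 M), 22 °C, N2 atmosphere, ethylene vented; light excluded
Reagents that add atoms: none
Why: The molybdenum neophylidene exchanges with the aryl vinyl group (or, reversibly, with a carbinol vinyl group) to give a substrate-bound alkylidene, which undergoes [2+2] cycloaddition with a vinyl group of the O–C(Me)(CH=CH2)2 unit and cycloreversion with release of ethylene. The closest known chemistry is the molybdenum-catalysed asymmetric ring-closing metathesis that desymmetrises prochiral trienes to cyclic tertiary ethers, together with the ring-closing metathesis of 2-vinylaryl allyl ethers to 2H-chromenes. Ring B closes as a six-membered ring by formation of the C3=C4 bond between the carbon on C4a and one carbinol vinyl carbon, and the ring enforces the cis geometry. C2 becomes a stereocentre because only one of its two diastereotopic vinyl groups enters the metallacyclobutane; the chiral biphenolate on molybdenum makes the two diastereomeric metallacycles unequal in energy, while the remote (R)-acyl centre should exert no bias. The step needs diastereotopic-group selectivity and ring closure ahead of intermolecular metathesis: the methyl and aryloxy groups on C2 differ strongly in the chiral pocket, six-ring closure at high dilution is fast, the surviving vinyl group sits on a quaternary carbon with no partner left, and the unstrained cis-styrenyl product is not reopened once ethylene is swept out. The only carbonyl group is an α-branched aryl ketone between two silyloxy groups, too shielded for exchange with the Mo=C bond, and the mild temperature keeps the triene below its [3,3] rearrangement.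

Step 10
Reactants: 12 (R)-1-[(R)-5,7-bis(tert-butyldimethylsilyloxy)-2-methyl-2-vinyl-2H-chromen-6-yl]-2-methylbutan-1-one; 13 1-bromo-2-methylprop-1-ene
Product: 15 (R)-1-[(R)-5,7-bis(tert-butyldimethylsilyloxy)-2-methyl-2-(4-methylpent-3-en-1-yl)-2H-chromen-6-yl]-2-methylbutan-1-one, via B-alkyl-9-BBN adduct 14 (not isolated)
Conditions: 9-BBN (1.3 equiv), THF, 0 °C to rt; then 13 (3 equiv), Pd(dppf)Cl2·CH2Cl2 (5 mol%), 3 M aq. K3PO4, DMF, rt
Reagents that add atoms: 9-borabicyclo[3.3.1]nonane (9-BBN; its atoms stay in 14 only), B1C2CCCC1CCC2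
Why: Anti-Markovnikov hydroboration with 9-BBN is selective for the monosubstituted vinyl group over the cis-disubstituted conjugated C3=C4 bond and the hindered ketone, and the B-alkyl Suzuki–Miyaura coupling with the alkenyl bromide builds the 4-methylpent-3-enyl chain without touching C2, whose configuration is therefore kept (any silyl ether lost to the base is harmless because both are removed in step 11).

Step 11
Reactants: 15 (R)-1-[(R)-5,7-bis(tert-butyldimethylsilyloxy)-2-methyl-2-(4-methylpent-3-en-1-yl)-2H-chromen-6-yl]-2-methylbutan-1-one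
Product: 16 (R)-1-[(R)-5,7-dihydroxy-2-methyl-2-(4-methylpent-3-en-1-yl)-2H-chromen-6-yl]-2-methylbutan-1-one
Conditions: TBAF (2.5 equiv), AcOH (2.5 equiv), THF, 0 °C
Reagents that add atoms: none
Why: Fluoride-induced cleavage of the two aryl silyl ethers, buffered with acetic acid, is mild enough for the chromene, the trisubstituted alkene and both stereocentres.

Step 12
Reactants: 16 (R)-1-[(R)-5,7-dihydroxy-2-methyl-2-(4-methylpent-3-en-1-yl)-2H-chromen-6-yl]-2-methylbutan-1-one
Product: 18 (R)-5-hydroxy-2,8,8-trimethyl-6-[(R)-2-methylbutanoyl]-2-(4-methylpent-3-en-1-yl)-2H-chromen-7(8H)-one (target), via 8-methylchromene 17 (not isolated)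
Conditions: NaOMe (5 equiv), MeI (excess), MeOH, 0 °C to rt; worked up cold, stored cold in the dark
Reagents that add atoms: iodomethane, CI
Why: Dearomatising gem-dimethylation of an acylphloroglucinol should methylate the phenoxide twice at C8, the only unsubstituted ring carbon, the second methylation leaving the C7 ketone and the chelated C5 enol; the acyl α-carbon is not deprotonated in the anionic vinylogous acid, and the step is placed last and run cold because the 2H-pyran ring of the dearomatised product could in principle scramble C2 by reversible electrocyclic ring opening.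

**Compound list**
1 | (R)-2-methylbutanoic acid | CC[C@@H](C)C(=O)O | starting material
2 | (R)-2-methylbutanoyl chloride | CC[C@@H](C)C(=O)Cl | intermediate
3 | phloroglucinol | Oc1cc(O)cc(O)c1 | starting material
4 | (R)-2-methyl-1-(2,4,6-trihydroxyphenyl)butan-1-one | CC[C@@H](C)C(=O)c1c(O)cc(O)cc1O | intermediate
5 | 3-methylpent-1-en-4-yn-3-ol (racemic) | C=CC(C)(O)C#C | starting material
6 | methyl (3-methylpent-1-en-4-yn-3-yl) carbonate (racemic) | C=CC(C)(OC(=O)OC)C#C | intermediate
7 | (2R)-1-[2,6-dihydroxy-4-[(3-methylpent-1-en-4-yn-3-yl)oxy]phenyl]-2-methylbutan-1-one (both configurations at the ether carbon) | CC[C@@H](C)C(=O)c1c(O)cc(OC(C)(C=C)C#C)cc1O | intermediate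
8 | 2,4-dihydroxy-3-[(R)-2-methylbutanoyl]-6-[(3-methylpent-1-en-4-yn-3-yl)oxy]benzaldehyde (both configurations at the ether carbon) | CC[C@@H](C)C(=O)c1c(O)cc(OC(C)(C=C)C#C)c(C=O)c1O | intermediate
9 | 2,4-bis(tert-butyldimethylsilyloxy)-3-[(R)-2-methylbutanoyl]-6-[(3-methylpent-1-en-4-yn-3-yl)oxy]benzaldehyde (both configurations at the ether carbon) | CC[C@@H](C)C(=O)c1c(O[Si](C)(C)C(C)(C)C)cc(OC(C)(C=C)C#C)c(C=O)c1O[Si](C)(C)C(C)(C)C | intermediate
10 | (2R)-1-[2,6-bis(tert-butyldimethylsilyloxy)-4-[(3-methylpent-1-en-4-yn-3-yl)oxy]-3-vinylphenyl]-2-methylbutan-1-one (both configurations at the ether carbon) | CC[C@@H](C)C(=O)c1c(O[Si](C)(C)C(C)(C)C)cc(OC(C)(C=C)C#C)c(C=C)c1O[Si](C)(C)C(C)(C)C | intermediate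
11 | (R)-1-[2,6-bis(tert-butyldimethylsilyloxy)-4-[(3-methylpenta-1,4-dien-3-yl)oxy]-3-vinylphenyl]-2-methylbutan-1-one | CC[C@@H](C)C(=O)c1c(O[Si](C)(C)C(C)(C)C)cc(OC(C)(C=C)C=C)c(C=C)c1O[Si](C)(C)C(C)(C)C | intermediate
12 | (R)-1-[(R)-5,7-bis(tert-butyldimethylsilyloxy)-2-methyl-2-vinyl-2H-chromen-6-yl]-2-methylbutan-1-one | CC[C@@H](C)C(=O)c1c(O[Si](C)(C)C(C)(C)C)cc2O[C@](C)(C=C)C=Cc2c1O[Si](C)(C)C(C)(C)C | intermediate
13 | 1-bromo-2-methylprop-1-ene | CC(C)=CBr | starting material
14 | (R)-1-[(R)-2-[2-(9-borabicyclo[3.3.1]nonan-9-yl)ethyl]-5,7-bis(tert-butyldimethylsilyloxy)-2-methyl-2H-chromen-6-yl]-2-methylbutan-1-one | CC[C@@H](C)C(=O)c1c(O[Si](C)(C)C(C)(C)C)cc2O[C@](C)(CCB3C4CCCC3CCC4)C=Cc2c1O[Si](C)(C)C(C)(C)C | intermediate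
15 | (R)-1-[(R)-5,7-bis(tert-butyldimethylsilyloxy)-2-methyl-2-(4-methylpent-3-en-1-yl)-2H-chromen-6-yl]-2-methylbutan-1-one | CC[C@@H](C)C(=O)c1c(O[Si](C)(C)C(C)(C)C)cc2O[C@](C)(CCC=C(C)C)C=Cc2c1O[Si](C)(C)C(C)(C)C | intermediate
16 | (R)-1-[(R)-5,7-dihydroxy-2-methyl-2-(4-methylpent-3-en-1-yl)-2H-chromen-6-yl]-2-methylbutan-1-one | CC[C@@H](C)C(=O)c1c(O)cc2O[C@](C)(CCC=C(C)C)C=Cc2c1O | intermediate
17 | (R)-1-[(R)-5,7-dihydroxy-2,8-dimethyl-2-(4-methylpent-3-en-1-yl)-2H-chromen-6-yl]-2-methylbutan-1-one | CC[C@@H](C)C(=O)c1c(O)c(C)c2O[C@](C)(CCC=C(C)C)C=Cc2c1O | intermediate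
18 | (R)-5-hydroxy-2,8,8-trimethyl-6-[(R)-2-methylbutanoyl]-2-(4-methylpent-3-en-1-yl)-2H-chromen-7(8H)-one | CC[C@@H](C)C(=O)C1=C(O)C2=C(O[C@](C)(CCC=C(C)C)C=C2)C(C)(C)C1=O | target

**Step count**
Total: 12 steps. Longest linear sequence: 11 steps (1 → 2 → 4 → 7 → 8 → 9 → 10 → 11 → 12 → 15 → 16 → 18); step 3 is a one-step side branch.

**Steps most likely to fail**

Step 9. The chiral molybdenum complex may not distinguish the two diastereotopic vinyl groups well enough, or initiation at the doubly ortho-substituted styrene may be so slow that catalyst decay or [3,3] rearrangement of the bis-allylic aryl ether overtakes ring closure. The fallback sets out from 11 and comes back at 12. Ring B is closed without asymmetric induction by the second-generation Hoveyda–Grubbs catalyst RuCl2(SIMes)(=CH-C6H4-2-OiPr) (SIMes = 1,3-dimesitylimidazolidin-2-ylidene) in CH2Cl2 at 40 °C, a catalyst that tolerates the ketone and engages hindered styrenes. This should give 12 together with its C2 epimer, (R)-1-[(S)-5,7-bis(tert-butyldimethylsilyloxy)-2-methyl-2-vinyl-2H-chromen-6-yl]-2-methylbutan-1-one F1. Because the (R)-acyl centre is already in place, the two are diastereomers and not enantiomers, so C2 is secured by separation instead of induction (preparative HPLC, on a cellulose carbamate phase if silica does not resolve them), and 12 re-enters at step 10.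

Step 4. Alkylation may spread over the ortho hydroxyls and the nucleophilic ring carbons, or run on to dialkylation. The fallback sets out from 4 and comes back at 7, and enforces the site by protecting groups instead of by acidity. Exhaustive silylation (TBSCl, imidazole, DMF) should give (R)-2-methyl-1-[2,4,6-tris(tert-butyldimethylsilyloxy)phenyl]butan-1-one F2. The unhindered silyl ether para to the ketone is then cleaved first (K2CO3, MeOH, 0 °C) to give (R)-1-[2,6-bis(tert-butyldimethylsilyloxy)-4-hydroxyphenyl]-2-methylbutan-1-one F3. This mono-phenol, whose ring is far less nucleophilic than that of 4, is etherified with 6 (CuCl2·2H2O, iPr2NEt, MeCN, 0 °C) to give (2R)-1-[2,6-bis(tert-butyldimethylsilyloxy)-4-[(3-methylpent-1-en-4-yn-3-yl)oxy]phenyl]-2-methylbutan-1-one F4. TBAF/AcOH in THF then frees the two phenols and gives 7.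

Step 5. The hydroxymethylated arene may be intercepted by a second arene (methylene-bridged dimerisation), or both free ring positions may be formylated, instead of clean monoformylation. The fallback sets out from 4 and comes back at 10. It brings in the vinyl group by cross-coupling before the ether exists, because an ortho-halogenated aryl propargyl or allyl ether would cyclise onto its own unsaturation under zerovalent palladium. Iodination of 4 (N-iodosuccinimide, MeCN, 0 °C) should give (R)-2-methyl-1-(2,4,6-trihydroxy-3-iodophenyl)butan-1-one F5. Stille coupling with tributyl(vinyl)stannane (Pd(PPh3)4, DMF, 70 °C) gives (R)-2-methyl-1-(2,4,6-trihydroxy-3-vinylphenyl)butan-1-one F6. Copper-catalysed etherification with 6 as in step 4, again at the hydroxyl para to the ketone, gives (2R)-1-[2,6-dihydroxy-4-[(3-methylpent-1-en-4-yn-3-yl)oxy]-3-vinylphenyl]-2-methylbutan-1-one F7, and silylation as in step 6 gives 10.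

Further compounds
F1 | step 9 | (R)-1-[(S)-5,7-bis(tert-butyldimethylsilyloxy)-2-methyl-2-vinyl-2H-chromen-6-yl]-2-methylbutan-1-one | CC[C@@H](C)C(=O)c1c(O[Si](C)(C)C(C)(C)C)cc2O[C@@](C)(C=C)C=Cc2c1O[Si](C)(C)C(C)(C)C
F2 | step 4 | (R)-2-methyl-1-[2,4,6-tris(tert-butyldimethylsilyloxy)phenyl]butan-1-one | CC[C@@H](C)C(=O)c1c(O[Si](C)(C)C(C)(C)C)cc(O[Si](C)(C)C(C)(C)C)cc1O[Si](C)(C)C(C)(C)C
F3 | step 4 | (R)-1-[2,6-bis(tert-butyldimethylsilyloxy)-4-hydroxyphenyl]-2-methylbutan-1-one | CC[C@@H](C)C(=O)c1c(O[Si](C)(C)C(C)(C)C)cc(O)cc1O[Si](C)(C)C(C)(C)C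
F4 | step 4 | (2R)-1-[2,6-bis(tert-butyldimethylsilyloxy)-4-[(3-methylpent-1-en-4-yn-3-yl)oxy]phenyl]-2-methylbutan-1-one (both configurations at the ether carbon) | CC[C@@H](C)C(=O)c1c(O[Si](C)(C)C(C)(C)C)cc(OC(C)(C=C)C#C)cc1O[Si](C)(C)C(C)(C)C
F5 | step 5 | (R)-2-methyl-1-(2,4,6-trihydroxy-3-iodophenyl)butan-1-one | CC[C@@H](C)C(=O)c1c(O)cc(O)c(I)c1O
F6 | step 5 | (R)-2-methyl-1-(2,4,6-trihydroxy-3-vinylphenyl)butan-1-one | CC[C@@H](C)C(=O)c1c(O)cc(O)c(C=C)c1O
F7 | step 5 | (2R)-1-[2,6-dihydroxy-4-[(3-methylpent-1-en-4-yn-3-yl)oxy]-3-vinylphenyl]-2-methylbutan-1-one (both configurations at the ether carbon) | CC[C@@H](C)C(=O)c1c(O)cc(OC(C)(C=C)C#C)c(C=C)c1O
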